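Time is the question here: the flask, which is birch itself, is asked about at 4.0 d, but birch has been followed only to 40.0 h. In a repeat, we watch whether target holds its level through the unseen stretch.

all flasks: starting material 0.050 M; catalyst 7.5 mM

| run | partner | second substrate | remark | time |
|---|---|---|---|---|
| birch | 0.090 M | 0.050 M | the very flask that is asked about, followed so far |  |
| maple | 0.045 M | 0.050 M | run made earlier |  |
| flask | 0.0900 M | 0.0500 M |  | 4.0 d |

birch run (percent of the starting material charged)

| time / h | starting material / % | target / % |
|---|---|---|
| 10.0 | 80.6 | 19.2 |
| 20.0 | 73.7 | 26.2 |
| 30.0 | 71.2 | 29.2 |
| 40.0 | 70.1 | 29.3 |

maple run (percent of the starting material charged)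

| time / d | starting material / % | target / % |
|---|---|---|
| 0.333 | 91.3 | 8.0 |
| 0.833 | 87.0 | 13.1 |
| 1.67 | 87.2 | 13.0 |
| 4.00 | 90.0 | 9.8 |

(scatter of a reading: 0.3 percentage points)

- at 4.0 d, what has stopped the reaction, if anything has (it is still moving / all of the starting material has reacted / forward and back rates have come level / no working catalyst is left / the partner has run out first)
- conversion of starting material at 4.0 d
- amount of target at 4.0 d, in percent of the starting material charged
- amount of target if the flask were left three thousand times as long, in percent of the starting material charged

- steps under discussion: starting material + partner + catalyst <-> catalyst + target; second substrate + partner + catalyst -> catalyst + second product; 2 second substrate -> homo dimer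
- the reaction counts as stopped when no species that holds the starting material changes by six tenths of a point or more over the second half of the time

We draw birch's target curve first. It gains 19.2% in the first 10.0 h, then 7 percentage points, 3 points and 0.1 points over the next equal stretches, against a scatter of 0.3 points. So the knee lies near 20.0 h, and the curve runs into a level near 29.3%.

Does that level last? The draining step has no way back, and each second substrate it uses takes one partner. In maple, the partner charge is below the second substrate charge, and target falls from 13.1% to 9.8% by 4.00 d. In birch, the partner charge is larger. We therefore define the spare partner as partner charged minus second substrate charged, counting every second substrate as taking a partner: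

spare partner = 0.0400 M

free partner = spare partner − target = 0.0253 M

level constant = (target / starting material) / free partner = 16.5 L mol⁻¹

This constant is a reading, and on birch it merely returns the level, so it checks nothing. Still, we commit: forward and back rates level by 4.0 d, with target near 29.3%, conversion near 29.9%, and the same target after the long wait.

The forecast differs. It says it is still moving, with conversion 26%, target 26% and finally 24%, holding that the “plateau near 29% is only temporary”.

The flask gives forward and back rates have come level, with conversion 29.8%, target 29.8% and finally 29.5%.

    starting material + partner + catalyst ⇌ catalyst + target (K = 14.0 L mol⁻¹, k = 0.860 L² mol⁻² min⁻¹)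
    second substrate + partner + catalyst → catalyst + second product (k = 3.30 L² mol⁻² min⁻¹)
    2 second substrate → homo dimer (k = 0.00340 L mol⁻¹ min⁻¹)

At 4.00 d, the flask's quotient by the same balance is 16.9 L mol⁻¹, against the 16.5 L mol⁻¹ read earlier. For the neighbour with 0.36 M of partner, the spare partner is 0.310 M. Putting the level constant into the same balance gives target 81.6%. That neighbour holds 79.2% target at 4.00 d.

The readings come from a simulation from invented constants; scatter was added.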